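**Retrosynthetic overview**
- Numbering: ring A is the acyl ring; ring B is the phenol-acid ring, counted from its carboxyl carbon (C1 CO2H, C2 OH, C3 CH3, C4 ester oxygen, C5 H, C6 CH3).
- The ring B C1 carboxyl is traced back to a C1 formyl group, and the C1–CHO bond is cut to give a depside phenol plus formaldehyde.
- Feature the plan rests on: without its C1 carbon, ring B is the monoester of C2-symmetric 2,5-dimethylresorcinol. Its free C2 hydroxyl has one unsubstituted ortho carbon only (C1), because the other ortho carbon (C3) carries a methyl group.
- The depside C(=O)–O bond is cut to 2,4-dimethoxy-3,6-dimethylbenzoyl chloride and the symmetric diol; the acid chloride comes from atraric acid by O-methylation, saponification and chlorination.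
- No ring is formed: both benzene rings are bought intact, and the target has no stereocenter.

Key step: step 5

Remark: 2,5-dimethylbenzene-1,3-diol, atraric acid and paraformaldehyde are taken as purchasable; the target is achiral, so no stereocontrol is needed anywhere.

**Step 1**
Reactants: 1 methyl 2,4-dihydroxy-3,6-dimethylbenzoate (atraric acid)
Product: 3 methyl 2,4-dimethoxy-3,6-dimethylbenzoate, via methyl 2-hydroxy-4-methoxy-3,6-dimethylbenzoate 2 (not isolated)
Conditions: MeI (excess), K2CO3, DMF, 50 °C
Reagents that add atoms: iodomethane, CI
Why: Williamson O-methylation (SN2 on MeI) of both phenoxides; the hydrogen-bonded, flanked C2 hydroxyl reacts after the C4 hydroxyl but should be driven to completion in DMF with excess MeI, while the methyl ester is inert to carbonate.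

**Step 2**
Reactants: 3 methyl 2,4-dimethoxy-3,6-dimethylbenzoate
Product: 4 2,4-dimethoxy-3,6-dimethylbenzoic acid
Conditions: KOH, DMSO/H2O, 90 °C; then cold 1 M HCl
Reagents that add atoms: potassium hydroxide (KOH), [K+].[OH-]
Why: Saponification (BAC2) of the di-ortho-substituted methyl ester needs the poorly solvated hydroxide of aqueous DMSO at elevated temperature, which leaves the aryl methyl ethers intact, and cold acidification avoids protodecarboxylation of the electron-rich acid.

**Step 3**
Reactants: 4 2,4-dimethoxy-3,6-dimethylbenzoic acid
Product: 5 2,4-dimethoxy-3,6-dimethylbenzoyl chloride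
Conditions: (COCl)2, DMF (cat.), CH2Cl2, 0 °C to rt; evaporate, use crude
Reagents that add atoms: oxalyl chloride, O=C(Cl)C(=O)Cl
Why: Acid chloride formation through the catalytic chloroiminium species from DMF and oxalyl chloride runs cold and without added acid, so the methyl ethers and the electron-rich ring should be untouched, and the by-products are gases.

**Step 4**
Reactants: 5 2,4-dimethoxy-3,6-dimethylbenzoyl chloride; 6 2,5-dimethylbenzene-1,3-diol
Product: 7 3-hydroxy-2,5-dimethylphenyl 2,4-dimethoxy-3,6-dimethylbenzoate
Conditions: 6 (3 equiv), Et3N, DMAP (cat.), THF, 0 °C to rt, slow addition of 5; excess 6 recovered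
Reagents that add atoms: none
Why: DMAP-catalysed O-acylation of a phenol by an aroyl chloride; the two hydroxyls of 6 are equivalent by symmetry, so any first acylation gives 7, and the excess of 6 with slow addition of 5 should suppress the diester.

**Step 5**
Reactants: 7 3-hydroxy-2,5-dimethylphenyl 2,4-dimethoxy-3,6-dimethylbenzoate; 8 formaldehyde (as paraformaldehyde)
Product: 10 4-formyl-3-hydroxy-2,5-dimethylphenyl 2,4-dimethoxy-3,6-dimethylbenzoate, via benzylic alcohol 9 (not isolated)
Conditions: MgCl2 (anhydrous, 2 equiv), Et3N (4 equiv), (CH2O)n (6 equiv), MeCN, reflux; then 1 M HCl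
Reagents that add atoms: formaldehyde 8 (as paraformaldehyde), C=O
Why: Et3N and MgCl2 convert the free ring B phenol into its chloromagnesium phenoxide, monomeric formaldehyde released from paraformaldehyde binds the same magnesium, and the carbon–carbon bond forms through a six-membered cyclic transition state at the adjacent ring B C1 carbon, giving after rearomatisation the magnesium-bound benzylic alcohol 9. A second magnesium-bound formaldehyde then accepts hydride from the benzylic alkoxide in an Oppenauer-type transfer, so that aldehyde 10 and methanol result. This is the Casnati–Skattebøl ortho-formylation of phenols (MgCl2, Et3N, paraformaldehyde), a known reaction type that is used on phenols with alkyl groups flanking the reacting ortho carbon and on phenols bearing ester groups. No ring is closed and no stereocenter is created. The step needs ortho over para selectivity (ring B C5–H is para to the hydroxyl), which the intramolecular delivery from magnesium secures, while the second ortho carbon (ring B C3) is blocked by its methyl group and ring A, having no phenoxide to bind magnesium, is not attacked. The depside ester is a di-ortho-substituted benzoate that should resist Et3N and the methanol formed, and it cannot migrate because the two ring B oxygens are meta to each other.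

**Step 6**
Reactants: 10 4-formyl-3-hydroxy-2,5-dimethylphenyl 2,4-dimethoxy-3,6-dimethylbenzoate
Product: 11 diffractaic acid, 4-[(2,4-dimethoxy-3,6-dimethylbenzoyl)oxy]-2-hydroxy-3,6-dimethylbenzoic acid
Conditions: NaClO2, NaH2PO4, 2-methyl-2-butene (large excess), t-BuOH/THF/H2O, 0 °C to rt; acidify to pH 3, extract without heating
Reagents that add atoms: sodium chlorite (NaClO2), [Na+].[O-]Cl=O
Why: Pinnick (Lindgren–Kraus) oxidation by chlorous acid converts the aldehyde into the carboxylic acid at buffered pH, where the aryl ester and free phenol should survive, and 2-methyl-2-butene traps the HOCl that would otherwise chlorinate the electron-rich rings.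

**Compound list**
1 | methyl 2,4-dihydroxy-3,6-dimethylbenzoate (atraric acid) | COC(=O)c1c(C)cc(O)c(C)c1O | starting material
2 | methyl 2-hydroxy-4-methoxy-3,6-dimethylbenzoate | COC(=O)c1c(C)cc(OC)c(C)c1O | intermediate (not isolated)
3 | methyl 2,4-dimethoxy-3,6-dimethylbenzoate | COC(=O)c1c(C)cc(OC)c(C)c1OC | intermediate
4 | 2,4-dimethoxy-3,6-dimethylbenzoic acid | COc1cc(C)c(C(=O)O)c(OC)c1C | intermediate
5 | 2,4-dimethoxy-3,6-dimethylbenzoyl chloride | COc1cc(C)c(C(=O)Cl)c(OC)c1C | intermediate
6 | 2,5-dimethylbenzene-1,3-diol | Cc1cc(O)c(C)c(O)c1 | starting material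
7 | 3-hydroxy-2,5-dimethylphenyl 2,4-dimethoxy-3,6-dimethylbenzoate | COc1cc(C)c(C(=O)Oc2cc(C)cc(O)c2C)c(OC)c1C | intermediate
8 | formaldehyde (used as paraformaldehyde) | C=O | starting material
9 | 3-hydroxy-4-(hydroxymethyl)-2,5-dimethylphenyl 2,4-dimethoxy-3,6-dimethylbenzoate | COc1cc(C)c(C(=O)Oc2cc(C)c(CO)c(O)c2C)c(OC)c1C | intermediate (not isolated)
10 | 4-formyl-3-hydroxy-2,5-dimethylphenyl 2,4-dimethoxy-3,6-dimethylbenzoate | COc1cc(C)c(C(=O)Oc2cc(C)c(C=O)c(O)c2C)c(OC)c1C | intermediate
11 | diffractaic acid | COc1cc(C)c(C(=O)Oc2cc(C)c(C(=O)O)c(O)c2C)c(OC)c1C | target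

**Step count**
Total steps: 6. Longest linear sequence: 6 steps (1 to 11); diol 6 and formaldehyde 8 enter as purchased materials.

**Steps most likely to fail**

Step 5 (key step). Bond formation at an ortho carbon flanked by the hydroxyl and the C6 methyl may be slow. The benzylic alcohol stage could then condense with a second phenol to give methylene-bridged dimers, or magnesium methoxide could transesterify the depside ester. Fallback: the formyl group is installed before the ester is made. Diol 6 is subjected to Vilsmeier–Haack formylation (POCl3, DMF, MeCN, 0 °C to rt), which by symmetry can give only one iminium salt, [(2,4-dihydroxy-3,6-dimethylphenyl)methylidene]dimethyliminium chloride F1. Aqueous hydrolysis at 50 °C then gives 2,4-dihydroxy-3,6-dimethylbenzaldehyde F2. In F2 the hydroxyl next to the formyl group is held in a hydrogen bond, so acylation with acid chloride 5 (Et3N, DMAP cat., THF, 0 °C) should take place at the other hydroxyl, para to the formyl group. This returns to the route at aldehyde 10.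

Step 6. Hypochlorous acid may escape the scavenger and chlorinate the electron-rich ring A C5 position, or chlorine dioxide may degrade the free phenol. Fallback: the carboxyl is carried from the start as a benzyl ester, so no oxidation is needed. Atraric acid 1 is hydrolysed (conc. H2SO4, rt, then ice) to 2,4-dihydroxy-3,6-dimethylbenzoic acid F3. Alkylation of its carboxylate (BnBr, KHCO3, DMF, rt) gives benzyl 2,4-dihydroxy-3,6-dimethylbenzoate F4. Acylation with acid chloride 5 (Et3N, DMAP cat., CH2Cl2) should go at the C4 hydroxyl, the C2 hydroxyl being hydrogen-bonded to the ester carbonyl, to give benzyl 4-[(2,4-dimethoxy-3,6-dimethylbenzoyl)oxy]-2-hydroxy-3,6-dimethylbenzoate F5. Hydrogenolysis (H2, Pd/C, EtOAc, rt) then returns to the route at the target 11.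

Step 4. Over-acylation to the diester, or sluggish reaction of the di-ortho-substituted acid chloride, may leave hard-to-separate mixtures. Fallback: the statistical event is moved to a cheap benzylation so that the acylation can be forced. Diol 6 is monobenzylated (BnBr 1 equiv, K2CO3, acetone, excess 6) to 3-(benzyloxy)-2,5-dimethylphenol F6. This is acylated with excess acid chloride 5 (NaH, THF, or Et3N/DMAP, warming as needed) to 3-(benzyloxy)-2,5-dimethylphenyl 2,4-dimethoxy-3,6-dimethylbenzoate F7. Hydrogenolysis (H2, Pd/C, EtOAc, rt), which leaves the aryl ester intact, returns to the route at phenol 7.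

**Further compounds**
F1 | step 5 | [(2,4-dihydroxy-3,6-dimethylphenyl)methylidene]dimethyliminium chloride | C[N+](C)=Cc1c(C)cc(O)c(C)c1O.[Cl-]
F2 | step 5 | 2,4-dihydroxy-3,6-dimethylbenzaldehyde | O=Cc1c(C)cc(O)c(C)c1O
F3 | step 6 | 2,4-dihydroxy-3,6-dimethylbenzoic acid | OC(=O)c1c(C)cc(O)c(C)c1O
F4 | step 6 | benzyl 2,4-dihydroxy-3,6-dimethylbenzoate | O=C(OCc1ccccc1)c1c(C)cc(O)c(C)c1O
F5 | step 6 | benzyl 4-[(2,4-dimethoxy-3,6-dimethylbenzoyl)oxy]-2-hydroxy-3,6-dimethylbenzoate | COc1cc(C)c(C(=O)Oc2cc(C)c(C(=O)OCc3ccccc3)c(O)c2C)c(OC)c1C
F6 | step 4 | 3-(benzyloxy)-2,5-dimethylphenol | Cc1cc(O)c(C)c(OCc2ccccc2)c1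
F7 | step 4 | 3-(benzyloxy)-2,5-dimethylphenyl 2,4-dimethoxy-3,6-dimethylbenzoate | COc1cc(C)c(C(=O)Oc2cc(C)cc(OCc3ccccc3)c2C)c(OC)c1C
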